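Cuts, in retrosynthetic order: the acyl–O bond of the C1′ ester; C3–C4 of the quinone ring (ring B: C1–C4, C4a, C8a); C1–C2; then in the side chain C3′=C4′ (cross metathesis) and C1′–C2′ (allylation).
Enabling feature: at the hydroquinone level, the unit C4(=O)–C4a=C8a–C1(=O)–C2(R)=C3H of ring B is the 4π-opened and 6π-closed isomer of a benzocyclobutenone. In that precursor C4 is the ring ketone, C1 is a carbinol bonded to C4, and C2=C3 is a 1-substituted vinyl group on C1; release of the four-ring strain pays for the C3–C4 bond.
Ring A (C4a, C5–C8, C8a) carries the same oxygen at C5 and C8, so the precursor 1,2-dione is mirror-symmetric, its two carbonyls are equivalent, and only one regioisomer can form.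
Forward order: ring A is bought, the four-membered ring comes from an aryne [2+2], oxidation gives the dione, a chiral alkenyllithium adds once, and heat turns the four-membered ring into ring B.
Deprotection uses naphthazarin tautomerism: ring B is trapped as its diacetate, ring A is oxidised to the quinone with loss of both methyl groups, and deacetylation gives the same dihydroxyquinone.
Stereochemistry: the only stereocentre, C1′ (R), comes from a reagent-controlled allylboration of 2-bromoacrolein, travels as a silyl ether, and is acylated on oxygen with retention.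

Key step: step 9

Remark: 5,8-dihydroxy-1,4-naphthoquinones exchange their quinone and hydroquinone rings by fast proton tautomerism, so the 2-substituted and 6-substituted drawings are treated as one compound, written as in the target SMILES.

Step 1
Reactants: 1 2-bromo-1,4-dimethoxybenzene; 2 1,1-diethoxyethene
Product: 5 3,6-dimethoxybenzocyclobutenone, via 3,6-dimethoxybenzyne 3 (not isolated), via diethyl ketal 4 (not isolated)
Conditions: NaNH2 (2 equiv), 2 (2 equiv), THF, reflux; then 1 M HCl, THF/H2O, rt
Reagents that add atoms: water, O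
Why: NaNH2 removes H-3, which lies between Br and OMe, bromide leaves, and the mirror-symmetric aryne 3 takes up the electron-rich ketene acetal in a stepwise [2+2] cycloaddition (aryne–ketene acetal cycloaddition) that can give only one regioisomer, after which dilute acid hydrolyses ketal 4 without touching the aryl methyl ethers.

Step 2
Reactants: 5 3,6-dimethoxybenzocyclobutenone
Product: 6 2,2-dibromo-3,6-dimethoxybenzocyclobutenone
Conditions: NBS (2.2 equiv), (BzO)2 (cat.), PhCF3, reflux
Reagents that add atoms: N-bromosuccinimide, O=C1CCC(=O)N1Br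
Why: Wohl–Ziegler bromination attacks the only benzylic C–H bonds, those of the ring CH2 next to the carbonyl, twice in succession, while the non-polar medium and the deactivating ketone hold back electrophilic bromination of the arene.

Step 3
Reactants: 6 2,2-dibromo-3,6-dimethoxybenzocyclobutenone
Product: 7 3,6-dimethoxybenzocyclobutene-1,2-dione
Conditions: AgNO3 (2.2 equiv), MeCN/H2O, 50 °C, dark
Reagents that add atoms: water, O
Why: Silver-assisted hydrolysis of a benzylic gem-dibromide, the classical way to a benzocyclobutenedione, should deliver the second carbonyl under conditions that leave the methyl ethers and the strained ring intact.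

Step 4
Reactants: 8 acrolein
Product: 10 2-bromoacrolein, via 2,3-dibromopropanal 9 (not isolated)
Conditions: Br2 (1.0 equiv), CH2Cl2, −78 °C to 0 °C; then Et3N (1.05 equiv), 0 °C; used fresh
Reagents that add atoms: bromine, BrBr
Why: Bromine adds across the alkene and Et3N then removes the acidic α-proton with loss of the β-bromide (bromination–dehydrobromination), the standard preparation of this aldehyde.

Step 5
Reactants: 10 2-bromoacrolein; 11 B-allyldiisopinocampheylborane built from (−)-α-pinene
Product: 13 (R)-2-bromohexa-1,5-dien-3-ol, via borinate ester 12 (not isolated)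
Conditions: 11 (1 M in pentane, 1.1 equiv), Et2O, −100 °C to −78 °C; then 3 M NaOH, 30% H2O2, 0 °C to rt
Reagents that add atoms: none
Why: Brown allylboration through a closed chair (Zimmerman–Traxler) transition state, in which the isopinocampheyl groups derived from (−)-α-pinene steer the allyl group to the aldehyde face that gives the R carbinol, the same sense as for aryl aldehydes and α-substituted enals, and the fast reaction at low temperature suits the polymerisable aldehyde.

Step 6
Reactants: 13 (R)-2-bromohexa-1,5-dien-3-ol
Product: 14 (R)-[(2-bromohexa-1,5-dien-3-yl)oxy](tert-butyl)dimethylsilane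
Conditions: TBSCl (1.2 equiv), imidazole (2.5 equiv), DMF, rt
Reagents that add atoms: tert-butyldimethylsilyl chloride, CC(C)(C)[Si](C)(C)Cl
Why: Standard silylation of a secondary alcohol gives an ether that withstands t-BuLi, heat, acetylation, tetravalent cerium and hydroxide and is a poor leaving group at C1′.

Step 7
Reactants: 14 (R)-[(2-bromohexa-1,5-dien-3-yl)oxy](tert-butyl)dimethylsilane; 15 2-methyl-2-butene
Product: 16 (R)-[(2-bromo-6-methylhepta-1,5-dien-3-yl)oxy](tert-butyl)dimethylsilane
Conditions: second-generation Grubbs catalyst RuCl2(=CHPh)(PCy3)(H2IMes) (3 mol %), 15 (large excess)/CH2Cl2, 40 °C, sealed vessel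
Reagents that add atoms: none
Why: Olefin cross metathesis with excess 2-methyl-2-butene turns the monosubstituted alkene into the prenyl terminus, whereas the 1,1-disubstituted, electron-poor bromoalkene should stay a spectator and a 1,5-diene has no viable ring-closing pathway.

Step 8
Reactants: 16 (R)-[(2-bromo-6-methylhepta-1,5-dien-3-yl)oxy](tert-butyl)dimethylsilane; 7 3,6-dimethoxybenzocyclobutene-1,2-dione
Product: 18 2-hydroxy-3,6-dimethoxy-2-[(3R)-3-(tert-butyldimethylsilyloxy)-6-methylhepta-1,5-dien-2-yl]benzocyclobutenone, via alkenyllithium 17 (not isolated)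
Conditions: t-BuLi (2.05 equiv), Et2O, −78 °C; cannulated into 7 (1.1 equiv), THF, −78 °C; sat. aq. NH4Cl at −78 °C
Reagents that add atoms: none
Why: Bromine–lithium exchange is followed by 1,2-addition of the alkenyllithium to the strained, highly electrophilic dione; inverse addition at −78 °C and the negative charge of the first adduct should stop the reaction at monoaddition, the equivalence of the two carbonyls removes any regiochemical question, and the new carbinol centre forms as an inconsequential epimer mixture because step 9 destroys it.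

Step 9
Reactants: 18 2-hydroxy-3,6-dimethoxy-2-[(3R)-3-(tert-butyldimethylsilyloxy)-6-methylhepta-1,5-dien-2-yl]benzocyclobutenone
Product: 22 2-[(1R)-1-(tert-butyldimethylsilyloxy)-4-methylpent-3-enyl]-5,8-dimethoxynaphthalene-1,4-diyl diacetate, via dienylketene 19 (not isolated), via naphthalenone 20 (not isolated), via hydroquinone 21 (not isolated)
Conditions: degassed p-xylene (0.02 M), reflux (138 °C), argon; cooled to rt; Ac2O (5 equiv), pyridine, DMAP (cat.), rt
Reagents that add atoms: acetic anhydride, CC(=O)OC(C)=O
Why: Heating opens the strained four-membered ring of 18 by conrotatory 4π electrocyclic cleavage of the C(=O)–C(OH) bond, and the donor hydroxyl turns outward (torquoselectivity), so the 1-substituted vinyl group turns inward and lies next to the ketene carbon of the o-quinoid dienylketene 19. A disrotatory 6π electrocyclisation then joins the ketene carbon (future C4) to the vinyl CH2 (future C3); this closes the six-membered ring B in a mode where all six ring atoms belong to the triene, restores the aromaticity of ring A and gives 20, whose enolisation gives hydroquinone 21. The closest known reaction type is the Moore rearrangement of 4-alkenyl-4-hydroxycyclobutenones and of 2-alkenyl-2-hydroxybenzocyclobutenones to hydroquinones and quinones. No new stereocentre arises: the carbinol carbon of 18 becomes sp2, so both epimers converge, and C1′ is a spectator under neutral aprotic conditions with the poor leaving group OTBS on it. The step needs periselectivity (6π closure rather than lactonisation of the hydroxyketene to a phthalide) and regiocontrol; wrong-way ring opening is reversible and feeds back through 18, and the place of the side chain next to C1 is fixed by the connectivity of 18. Acetylation in the same flask removes the air- and heat-sensitive hydroquinone and blocks the o-quinone-methide pathway that would erase C1′.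

Step 10
Reactants: 22 2-[(1R)-1-(tert-butyldimethylsilyloxy)-4-methylpent-3-enyl]-5,8-dimethoxynaphthalene-1,4-diyl diacetate
Product: 23 2-[(1R)-1-(tert-butyldimethylsilyloxy)-4-methylpent-3-enyl]-5,8-dioxo-5,8-dihydronaphthalene-1,4-diyl diacetate
Conditions: (NH4)2Ce(NO3)6 (2.5 equiv), MeCN/H2O, 0 °C
Reagents that add atoms: water, O
Why: Tetravalent cerium takes two electrons from the more electron-rich ring A (two methoxy donors) rather than from the diacetoxy ring B, water adds at C5 and C8 and methanol leaves (oxidative demethylation of a hydroquinone dimethyl ether), a process that at 0 °C should outrun attack on the trisubstituted alkene and the silyl ether.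

Step 11
Reactants: 23 2-[(1R)-1-(tert-butyldimethylsilyloxy)-4-methylpent-3-enyl]-5,8-dioxo-5,8-dihydronaphthalene-1,4-diyl diacetate
Product: 24 O-(tert-butyldimethylsilyl)shikonin
Conditions: LiOH (4 equiv), THF/H2O, 0 °C, argon; then 1 M HCl to pH 3–4
Reagents that add atoms: none
Why: Saponification of the two activated aryl acetates frees the dihydroxyquinone, whose proton tautomerism exchanges the roles of rings A and B, while the alkyl silyl ether and C1′ are inert to cold hydroxide, to which this chromophore is tolerant under argon.

Step 12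
Reactants: 24 O-(tert-butyldimethylsilyl)shikonin
Product: 25 shikonin
Conditions: HF·pyridine, pyridine/THF, 0 °C to rt, plastic vessel
Reagents that add atoms: none
Why: Fluoride-driven cleavage of the Si–O bond breaks no bond at C1′, and the buffered medium should avoid acid ionisation of the side-chain carbinol.

Step 13
Reactants: 25 shikonin; 26 3-hydroxy-3-methylbutanoic acid
Product: 27 β-hydroxyisovalerylshikonin (β-HIVS)
Conditions: DCC (1.2 equiv), DMAP (0.15 equiv), 26 (1.2 equiv), CH2Cl2, 0 °C to rt, argon, dark
Reagents that add atoms: none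
Why: Steglich esterification should acylate only the C1′ hydroxyl, because the two peri phenols are locked in strong hydrogen bonds to the quinone carbonyls and the tertiary hydroxyl of 26 is hindered, and acylation on oxygen keeps the R configuration.

Compound list
1 | 2-bromo-1,4-dimethoxybenzene | COc1ccc(OC)c(Br)c1 | starting material
2 | 1,1-diethoxyethene (ketene diethyl acetal) | C=C(OCC)OCC | starting material
3 | 3,6-dimethoxybenzyne | COC1=CC=C(OC)C#C1 | intermediate
4 | 7,7-diethoxy-2,5-dimethoxybicyclo[4.2.0]octa-1,3,5-triene (diethyl ketal of 5) | COc1ccc(OC)c2c1CC2(OCC)OCC | intermediate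
5 | 3,6-dimethoxybenzocyclobutenone (2,5-dimethoxybicyclo[4.2.0]octa-1,3,5-trien-7-one) | COc1ccc(OC)c2c1CC2=O | intermediate
6 | 2,2-dibromo-3,6-dimethoxybenzocyclobutenone | COc1ccc(OC)c2c1C(Br)(Br)C2=O | intermediate
7 | 3,6-dimethoxybenzocyclobutene-1,2-dione | COc1ccc(OC)c2c1C(=O)C2=O | intermediate
8 | acrolein | C=CC=O | starting material
9 | 2,3-dibromopropanal (racemic) | O=CC(Br)CBr | intermediate
10 | 2-bromoacrolein | C=C(Br)C=O | intermediate
11 | B-allyldiisopinocampheylborane built from (−)-α-pinene (commercial solution in pentane) | C=CCB([C@H]1C[C@H]2C[C@@H]([C@@H]1C)C2(C)C)[C@H]1C[C@H]2C[C@@H]([C@@H]1C)C2(C)C | starting material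
12 | (R)-2-bromohexa-1,5-dien-3-yl diisopinocampheylborinate | C=CC[C@@H](OB([C@H]1C[C@H]2C[C@@H]([C@@H]1C)C2(C)C)[C@H]1C[C@H]2C[C@@H]([C@@H]1C)C2(C)C)C(Br)=C | intermediate
13 | (R)-2-bromohexa-1,5-dien-3-ol | C=CC[C@@H](O)C(Br)=C | intermediate
14 | (R)-[(2-bromohexa-1,5-dien-3-yl)oxy](tert-butyl)dimethylsilane | C=CC[C@@H](O[Si](C)(C)C(C)(C)C)C(Br)=C | intermediate
15 | 2-methyl-2-butene | CC=C(C)C | starting material
16 | (R)-[(2-bromo-6-methylhepta-1,5-dien-3-yl)oxy](tert-butyl)dimethylsilane | CC(C)=CC[C@@H](O[Si](C)(C)C(C)(C)C)C(Br)=C | intermediate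
17 | (R)-[3-(tert-butyldimethylsilyloxy)-6-methylhepta-1,5-dien-2-yl]lithium | CC(C)=CC[C@@H](O[Si](C)(C)C(C)(C)C)C([Li])=C | intermediate
18 | 2-hydroxy-3,6-dimethoxy-2-[(3R)-3-(tert-butyldimethylsilyloxy)-6-methylhepta-1,5-dien-2-yl]benzocyclobutenone (both epimers at the ring carbinol carbon) | CC(C)=CC[C@@H](O[Si](C)(C)C(C)(C)C)C(=C)C1(O)C(=O)c2c(OC)ccc(OC)c21 | intermediate
19 | ring-opened o-quinoid dienylketene (hydroxyl outward, vinyl group next to the ketene) | CC(C)=CC[C@@H](O[Si](C)(C)C(C)(C)C)C(=C)/C(O)=C1\C(=C=O)C(OC)=CC=C1OC | intermediate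
20 | 3-[(1R)-1-(tert-butyldimethylsilyloxy)-4-methylpent-3-enyl]-4-hydroxy-5,8-dimethoxynaphthalen-1(2H)-one | CC(C)=CC[C@@H](O[Si](C)(C)C(C)(C)C)C1=C(O)c2c(OC)ccc(OC)c2C(=O)C1 | intermediate
21 | 2-[(1R)-1-(tert-butyldimethylsilyloxy)-4-methylpent-3-enyl]-5,8-dimethoxynaphthalene-1,4-diol | CC(C)=CC[C@@H](O[Si](C)(C)C(C)(C)C)c1cc(O)c2c(OC)ccc(OC)c2c1O | intermediate
22 | 2-[(1R)-1-(tert-butyldimethylsilyloxy)-4-methylpent-3-enyl]-5,8-dimethoxynaphthalene-1,4-diyl diacetate | CC(C)=CC[C@@H](O[Si](C)(C)C(C)(C)C)c1cc(OC(C)=O)c2c(OC)ccc(OC)c2c1OC(C)=O | intermediate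
23 | 2-[(1R)-1-(tert-butyldimethylsilyloxy)-4-methylpent-3-enyl]-5,8-dioxo-5,8-dihydronaphthalene-1,4-diyl diacetate (5,8-diacetoxy-6-substituted 1,4-naphthoquinone) | CC(C)=CC[C@@H](O[Si](C)(C)C(C)(C)C)c1cc(OC(C)=O)c2C(=O)C=CC(=O)c2c1OC(C)=O | intermediate
24 | O-(tert-butyldimethylsilyl)shikonin | CC(C)=CC[C@@H](O[Si](C)(C)C(C)(C)C)C1=CC(=O)c2c(O)ccc(O)c2C1=O | intermediate
25 | shikonin, 5,8-dihydroxy-2-[(1R)-1-hydroxy-4-methylpent-3-enyl]-1,4-naphthoquinone | CC(C)=CC[C@@H](O)C1=CC(=O)c2c(O)ccc(O)c2C1=O | intermediate
26 | 3-hydroxy-3-methylbutanoic acid | CC(C)(O)CC(=O)O | starting material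
27 | β-hydroxyisovalerylshikonin (β-HIVS) | CC(C)=CC[C@@H](OC(=O)CC(C)(C)O)C1=CC(=O)c2c(O)ccc(O)c2C1=O | target

Total step count: 13. Longest linear sequence: 10 (steps 4–13, from acrolein); the dione branch (steps 1–3) joins at step 8.

Steps most likely to fail

Step 9.
- What may go wrong: inward rotation of the hydroxyl with lactonisation of the hydroxyketene to a phthalide. Alternatively, the hot electron-rich hydroquinone may lose silanol through an o-quinone methide, with erosion of C1′.
- Fallback: it sets out from 16 and 7 and comes back at 22.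
- Bromide 16 is dehydrobrominated with LDA (THF, −78 °C to 0 °C) to the terminal alkyne F1.
- n-BuLi turns this into the lithium acetylide F2, which adds to 7 at −78 °C to give the alkynyl carbinol F3.
- Heating in p-xylene starts the alkynyl variant of the Moore rearrangement: ring opening, closure of the ketene carbon onto the distal alkyne carbon to a diradical, and hydrogen transfer from the hydroxyl. This should give the dimethoxynaphthoquinone F4 directly at the quinone level, so no hydroquinone is exposed to heat.
- Because ring A is mirror-symmetric, the side chain ends at the same position.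
- Reductive acetylation at rt (Zn dust, Ac2O, pyridine) then gives 22.

Step 8.
- What may go wrong: a second addition to the remaining carbonyl, and base-induced ring opening or rearrangement of the lithium alkoxide next to the ketone before the quench.
- Fallback: it sets out from 7 and comes back at 18.
- One carbonyl of 7 is masked (HC(OMe)3, MeOH, TsOH cat.) as the mono(dimethyl ketal) F5.
- Alkenyllithium 17 adds to the only ketone left to give the ketal carbinol F6.
- Mild hydrolysis (aqueous oxalic acid on silica, CH2Cl2) frees 18.

Step 13.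
- What may go wrong: self-acylation, β-lactone formation or dehydration of the activated β-hydroxy acid, and partial acylation of the phenols when the reaction is forced.
- Fallback: it sets out from 26 and 25 and comes back at 27.
- Acid 26 is persilylated (TESOTf, 2,6-lutidine, CH2Cl2) to the silyl ester silyl ether F7.
- The silyl ester alone is cleaved (K2CO3, MeOH/H2O, then citric acid) to the protected acid F8.
- This is coupled with 25 (DCC, DMAP, CH2Cl2) to the protected ester F9.
- HF·pyridine in THF at 0 °C removes the tertiary silyl ether to give 27.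

Further compounds
F1 | step 9 | (R)-tert-butyl(dimethyl)[(6-methylhept-5-en-1-yn-3-yl)oxy]silane | CC(C)=CC[C@@H](O[Si](C)(C)C(C)(C)C)C#C
F2 | step 9 | lithium acetylide of F1 | CC(C)=CC[C@@H](O[Si](C)(C)C(C)(C)C)C#C[Li]
F3 | step 9 | 2-hydroxy-3,6-dimethoxy-2-[(3R)-3-(tert-butyldimethylsilyloxy)-6-methylhept-5-en-1-ynyl]benzocyclobutenone (both carbinol epimers) | CC(C)=CC[C@@H](O[Si](C)(C)C(C)(C)C)C#CC1(O)C(=O)c2c(OC)ccc(OC)c21
F4 | step 9 | 2-[(1R)-1-(tert-butyldimethylsilyloxy)-4-methylpent-3-enyl]-5,8-dimethoxy-1,4-naphthoquinone | CC(C)=CC[C@@H](O[Si](C)(C)C(C)(C)C)C1=CC(=O)c2c(OC)ccc(OC)c2C1=O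
F5 | step 8 | 2,2,3,6-tetramethoxybenzocyclobutenone (mono(dimethyl ketal) of 7) | COc1ccc(OC)c2c1C(=O)C2(OC)OC
F6 | step 8 | 1-[(3R)-3-(tert-butyldimethylsilyloxy)-6-methylhepta-1,5-dien-2-yl]-2,2,3,6-tetramethoxybenzocyclobuten-1-ol (both carbinol epimers) | CC(C)=CC[C@@H](O[Si](C)(C)C(C)(C)C)C(=C)C1(O)c2c(OC)ccc(OC)c2C1(OC)OC
F7 | step 13 | triethylsilyl 3-methyl-3-(triethylsilyloxy)butanoate | CC[Si](CC)(CC)OC(=O)CC(C)(C)O[Si](CC)(CC)CC
F8 | step 13 | 3-methyl-3-(triethylsilyloxy)butanoic acid | CC[Si](CC)(CC)OC(C)(C)CC(=O)O
F9 | step 13 | O-triethylsilyl-β-hydroxyisovalerylshikonin | CC(C)=CC[C@@H](OC(=O)CC(C)(C)O[Si](CC)(CC)CC)C1=CC(=O)c2c(O)ccc(O)c2C1=O
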